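**Retrosynthetic overview**
1. Locants follow labdane numbering (ring A: C1–C5, C10; ring B: C5–C10; oxocane: C8–O–C15–C14–C13–C12–C11–C9; C17 on C8, C20 on C10); all configurations are stated explicitly. The epoxide oxygen goes on last by Shi epoxidation of a C13=C14 olefin, which comes from reductive 1,3-transposition of a C14 ketone/C12=C13 enone.
2. Ring B is closed by the C9–C10 bond: H-atom transfer to a C10=C20 methylene gives the tertiary C10 radical, which adds 6-exo to C9, the δ-carbon of an oxocane dienone (C14=O, C12=C13, C9=C11).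
3. Enabling feature: C10 is a quaternary carbon whose methyl (C20) can be born as an exocyclic methylene, and C9 is linked through C11–C12 to the oxidised C13/C14 pair of the oxocane, so the future epoxide carbons, at another oxidation level, activate C9; the ring oxygen on C8 lies anti to the new bond and fixes the trans fusion.
4. Oxocane: ring-closing metathesis (C9=C11) after aldol (C12–C13) and O-alkylation of the C8 tertiary alcohol. Ring A: catalyst-controlled bromonium cyclisation of (3S)-nerolidyl acetate, which brings C8 from the chiral pool.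
5. Order of ring formation: ring A, oxocane, ring B; then the epoxide oxygen.

Key step: step 9

Assumption: (3S,6E)-nerolidol (natural trans-nerolidol) is taken to be purchasable as the single enantiomer.

**Route**

Step 1
Reactants: 1 (3S,6E)-nerolidol
Product: 2 (3S,6E)-nerolidyl acetate
Conditions: Ac2O, Et3N, DMAP (cat.), CH2Cl2, rt
Reagents that add atoms: acetic anhydride, CC(=O)OC(C)=O
Why: DMAP-catalysed acylation of the tertiary allylic alcohol under basic conditions (no allylic transposition) makes the C8 oxygen a non-nucleophilic ester, so that it cannot trap the C10 cation of step 2; C8 is untouched.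

Step 2
Reactants: 2 (3S,6E)-nerolidyl acetate
Product: 3 (3S)-5-[(1S,3R)-3-bromo-2,2-dimethyl-6-methylidenecyclohexyl]-3-methylpent-1-en-3-yl acetate
Conditions: DBDMH (0.55 equiv), BINOL-derived chiral N-triflyl thiophosphoramide (10 mol %, the enantiomer that gives 3R), toluene/CH2Cl2, −78 °C
Reagents that add atoms: 1,3-dibromo-5,5-dimethylhydantoin (DBDMH), CC1(C)N(Br)C(=O)N(Br)C1=O
Why: Proposed new method: the P=S Lewis base takes Br+ from DBDMH and hands it, inside a chiral ion pair, to one face of the terminal trisubstituted olefin (the most electron-rich and most accessible one), the C5=C10 olefin attacks 6-endo through a chair with Br and the side chain equatorial (this should fix 3R and 5S, cis), and the tertiary C10 cation, with no nucleophile in reach, loses a C20 proton to the hydantoin anion; the closest known reaction types are the Lewis-base-catalysed enantioselective bromonium polyene cyclisation of homogeranyl arenes and the reagent-based bromonium monocyclisation of geranyl esters.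

Step 3
Reactants: 3 (3S)-5-[(1S,3R)-3-bromo-2,2-dimethyl-6-methylidenecyclohexyl]-3-methylpent-1-en-3-yl acetate
Product: 4 (3S)-5-[(1S,3R)-3-bromo-2,2-dimethyl-6-methylidenecyclohexyl]-3-methylpent-1-en-3-ol
Conditions: K2CO3, MeOH, 40 °C
Reagents that add atoms: none
Why: Transesterification frees the tertiary alcohol, and the equatorial neopentyl bromide, which has no anti-periplanar hydrogen and no open backside, should survive the carbonate.

Step 4
Reactants: 4 (3S)-5-[(1S,3R)-3-bromo-2,2-dimethyl-6-methylidenecyclohexyl]-3-methylpent-1-en-3-ol, 5 2-bromo-N-methoxy-N-methylacetamide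
Product: 6 2-{[(3S)-5-[(1S,3R)-3-bromo-2,2-dimethyl-6-methylidenecyclohexyl]-3-methylpent-1-en-3-yl]oxy}-N-methoxy-N-methylacetamide
Conditions: NaH, THF, 0 °C; then 5, Bu4NI (cat.), 0 °C to rt
Reagents that add atoms: none
Why: Williamson etherification, in which the tertiary alkoxide displaces bromide from the activated α-halo amide, places C15 and C14 on the C8 oxygen without touching C8.

Step 5
Reactants: 6 the Weinreb amide ether, 7 ethylmagnesium bromide
Product: 8 1-{[(3S)-5-[(1S,3R)-3-bromo-2,2-dimethyl-6-methylidenecyclohexyl]-3-methylpent-1-en-3-yl]oxy}butan-2-one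
Conditions: THF, 0 °C; aqueous work-up
Reagents that add atoms: none
Why: Weinreb ketone synthesis, whose chelated tetrahedral adduct stops at mono-addition, gives the ethyl ketone that carries C13 and C16.

Step 6
Reactants: 8 the ethyl ketone, 9 acrolein
Product: 10 1-{[(3S)-5-[(1S,3R)-3-bromo-2,2-dimethyl-6-methylidenecyclohexyl]-3-methylpent-1-en-3-yl]oxy}-4-hydroxy-3-methylhex-5-en-2-one (diastereomer mixture at C3 and C4 of the hexenone)
Conditions: LDA (commercial solution), THF, −78 °C; then 9, −78 °C; aqueous work-up
Reagents that add atoms: none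
Why: Kinetic lithium enolate aldol addition, in which LDA should deprotonate the ethyl CH2 and not the methylene flanked by the bulky tertiary alkoxy group, joins C12 to C13 by 1,2-addition to acrolein; the two new centres are erased in step 8.

Step 7
Reactants: 10 the aldol adduct
Product: 11 (6Z,8S)-8-{2-[(1S,3R)-3-bromo-2,2-dimethyl-6-methylidenecyclohexyl]ethyl}-5-hydroxy-4,8-dimethyloxoc-6-en-3-one (ring numbered from O; mixture at C4 and C5)
Conditions: second-generation Grubbs catalyst (5 mol %), CH2Cl2 (2 mM), 40 °C
Reagents that add atoms: none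
Why: Ring-closing metathesis, in which the carbene loads at the unhindered allylic-carbinol olefin and closes onto the vinyl group on the quaternary C8 (helped by gem-disubstitution), should give the oxocane with a necessarily cis C9=C11 bond.

Step 8
Reactants: 11 the hydroxy oxocenone
Product: 13 (4Z,6Z,8S)-8-{2-[(1S,3R)-3-bromo-2,2-dimethyl-6-methylidenecyclohexyl]ethyl}-4,8-dimethyloxoca-4,6-dien-3-one, via allylic mesylate 12 (not isolated)
Conditions: MsCl, Et3N, CH2Cl2, 0 °C; then DBU, rt
Reagents that add atoms: methanesulfonyl chloride, CS(Cl)(=O)=O (its atoms stay in 12 only)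
Why: Mesylation and E1cB elimination of the β-sulfonyloxy ketone through the C13 enolate give the ring dienone, whose C12=C13 bond can only be cis in the eight-membered ring.

Step 9
Reactants: 13 the oxocane dienone
Product: 15 (3R,5S,8S,9S,10R,12Z)-3-bromo-8,15-epoxylabd-12-en-14-one, via nonconjugated enone 14 (not isolated)
Conditions: Fe(acac)3 (30 mol %), PhSiH3 (2.5 equiv), EtOH/ethylene glycol 5:1 (0.02 M), 60 °C; then DBU (0.2 equiv), rt
Reagents that add atoms: none
Why: Proposed new method: Fe(acac)3 and PhSiH3 form an iron hydride that transfers H• to C20 of the only electron-rich olefin, the tertiary C10 radical adds to C9, the δ-terminus of the dienone, the delocalised oxypentadienyl radical is reduced and protonated (first at C13, giving 14) and DBU then conjugates the enone to 15; the closest known reaction type is the iron-hydride (MHAT) reductive olefin coupling, whose intramolecular 1,4-Giese mode builds quaternary centres of decalins, extended here to the vinylogous 1,6-mode on a medium-ring dienone. Ring B closes by 6-exo-trig attack through a chair. C9 is set by that chair: C11 is equatorial and the ring oxygen on C8 lies anti to the forming bond, which is the trans fusion, whereas the other rotamer would push the tether inside the oxocane against C12. C10 is set by ring A and C8: the tether on C5 is equatorial, and only the trans-decalin chair keeps both C1 and C4 equatorial on ring B, the cis alternative placing C1 syn-axial to the C8 methyl. The step needs chemoselective H-atom transfer (the dienone olefins are electron-poor and there is no other π-bond), δ- rather than β-attack (six-membered against eight-membered closure) and survival of the secondary neopentyl bromide, which the silane/iron system should not reduce.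

Step 10
Reactants: 15 the tricyclic enone
Product: 16 (3R,5S,8S,9S,10R,12Z)-3-bromo-8,15-epoxylabd-12-en-14-one p-toluenesulfonylhydrazone
Conditions: TsNHNH2, PPTS (cat.), EtOH, 60 °C
Reagents that add atoms: p-toluenesulfonyl hydrazide, Cc1ccc(cc1)S(=O)(=O)NN
Why: Condensation of the ketone to its tosylhydrazone prepares the reductive transposition.

Step 11
Reactants: 16 the tosylhydrazone
Product: 19 (3R,5S,8S,9S,10R,13Z)-3-bromo-8,15-epoxylabd-13-ene, via allyl tosylhydrazine 17 (not isolated), via allyl diazene 18 (not isolated)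
Conditions: catecholborane, CHCl3, 0 °C; then NaOAc·3H2O, 60 °C
Reagents that add atoms: none
Why: Kabalka reduction of an enone tosylhydrazone: hydride adds 1,2 to C=N, sulfinate is eliminated, and the allylic diazene loses N2 by a retro-ene shift of hydrogen to C12, which moves the olefin to C13=C14 (cis in the ring) and removes the C14 oxygen.

Step 12
Reactants: 19 the tricyclic oxocene
Product: 20 (3R,5S,8S,9S,10R,13S,14R)-3-bromo-8,15:13,14-diepoxylabdane (CNP0311742.1)
Conditions: Shi ketone (D-fructose-derived, 30 mol %), KHSO5, K2CO3, Bu4NHSO4, MeCN/dimethoxymethane/aqueous buffer pH 10.5, 0 °C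
Reagents that add atoms: potassium peroxymonosulfate, [K+].[O-]S(=O)(=O)OO
Why: Shi asymmetric epoxidation: the chiral dioxirane should deliver oxygen through the spiro transition state to the olefin face that gives the (R,R) sense with 1-substituted cycloalkenes, which corresponds to (13S,14R) here; reagent control is wanted because the two faces of the nearly twofold-symmetric oxocene differ little.

**Compound list**
1 | (3S,6E)-nerolidol | CC(C)=CCC/C(C)=C/CC[C@](C)(O)C=C | starting material
2 | (3S,6E)-nerolidyl acetate | CC(C)=CCC/C(C)=C/CC[C@](C)(OC(C)=O)C=C | intermediate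
3 | (3S)-5-[(1S,3R)-3-bromo-2,2-dimethyl-6-methylidenecyclohexyl]-3-methylpent-1-en-3-yl acetate | CC1(C)[C@H](Br)CCC(=C)[C@@H]1CC[C@](C)(OC(C)=O)C=C | intermediate
4 | (3S)-5-[(1S,3R)-3-bromo-2,2-dimethyl-6-methylidenecyclohexyl]-3-methylpent-1-en-3-ol | CC1(C)[C@H](Br)CCC(=C)[C@@H]1CC[C@](C)(O)C=C | intermediate
5 | 2-bromo-N-methoxy-N-methylacetamide | CON(C)C(=O)CBr | starting material
6 | 2-{[(3S)-5-[(1S,3R)-3-bromo-2,2-dimethyl-6-methylidenecyclohexyl]-3-methylpent-1-en-3-yl]oxy}-N-methoxy-N-methylacetamide | CC1(C)[C@H](Br)CCC(=C)[C@@H]1CC[C@](C)(OCC(=O)N(C)OC)C=C | intermediate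
7 | ethylmagnesium bromide | CC[Mg]Br | starting material
8 | 1-{[(3S)-5-[(1S,3R)-3-bromo-2,2-dimethyl-6-methylidenecyclohexyl]-3-methylpent-1-en-3-yl]oxy}butan-2-one | CC1(C)[C@H](Br)CCC(=C)[C@@H]1CC[C@](C)(OCC(=O)CC)C=C | intermediate
9 | acrolein | C=CC=O | starting material
10 | 1-{[(3S)-5-[(1S,3R)-3-bromo-2,2-dimethyl-6-methylidenecyclohexyl]-3-methylpent-1-en-3-yl]oxy}-4-hydroxy-3-methylhex-5-en-2-one (diastereomer mixture) | CC1(C)[C@H](Br)CCC(=C)[C@@H]1CC[C@](C)(OCC(=O)C(C)C(O)C=C)C=C | intermediate
11 | (6Z,8S)-8-{2-[(1S,3R)-3-bromo-2,2-dimethyl-6-methylidenecyclohexyl]ethyl}-5-hydroxy-4,8-dimethyloxoc-6-en-3-one (mixture at C4, C5) | CC1(C)[C@H](Br)CCC(=C)[C@@H]1CC[C@]1(C)OCC(=O)C(C)C(O)/C=C\1 | intermediate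
12 | 5-methanesulfonate of 11 | CC1(C)[C@H](Br)CCC(=C)[C@@H]1CC[C@]1(C)OCC(=O)C(C)C(OS(C)(=O)=O)/C=C\1 | intermediate (not isolated)
13 | (4Z,6Z,8S)-8-{2-[(1S,3R)-3-bromo-2,2-dimethyl-6-methylidenecyclohexyl]ethyl}-4,8-dimethyloxoca-4,6-dien-3-one | CC1(C)[C@H](Br)CCC(=C)[C@@H]1CC[C@]1(C)OCC(=O)/C(C)=C\C=C/1 | intermediate
14 | (3R,5S,8S,9S,10R,11Z)-3-bromo-8,15-epoxylabd-11-en-14-one (C13 epimers) | CC1(C)[C@H](Br)CC[C@]2(C)[C@@H]1CC[C@]1(C)OCC(=O)C(C)/C=C\[C@@H]21 | intermediate (not isolated)
15 | (3R,5S,8S,9S,10R,12Z)-3-bromo-8,15-epoxylabd-12-en-14-one | CC1(C)[C@H](Br)CC[C@]2(C)[C@@H]1CC[C@]1(C)OCC(=O)/C(C)=C\C[C@@H]21 | intermediate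
16 | p-toluenesulfonylhydrazone of 15 | CC1(C)[C@H](Br)CC[C@]2(C)[C@@H]1CC[C@]1(C)OCC(=NNS(=O)(=O)c3ccc(C)cc3)/C(C)=C\C[C@@H]21 | intermediate
17 | (3R,5S,8S,9S,10R,12Z)-3-bromo-8,15-epoxy-14-(2-tosylhydrazinyl)labd-12-ene (C14 epimers) | CC1(C)[C@H](Br)CC[C@]2(C)[C@@H]1CC[C@]1(C)OCC(NNS(=O)(=O)c3ccc(C)cc3)/C(C)=C\C[C@@H]21 | intermediate (not isolated)
18 | (3R,5S,8S,9S,10R,12Z)-3-bromo-14-diazenyl-8,15-epoxylabd-12-ene (C14 epimers) | CC1(C)[C@H](Br)CC[C@]2(C)[C@@H]1CC[C@]1(C)OCC(N=N)/C(C)=C\C[C@@H]21 | intermediate (not isolated)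
19 | (3R,5S,8S,9S,10R,13Z)-3-bromo-8,15-epoxylabd-13-ene | CC1(C)[C@H](Br)CC[C@]2(C)[C@@H]1CC[C@]1(C)OC/C=C(C)\CC[C@@H]21 | intermediate
20 | (3R,5S,8S,9S,10R,13S,14R)-3-bromo-8,15:13,14-diepoxylabdane (CNP0311742.1) | CC1(C)[C@H](Br)CC[C@]2(C)[C@@H]1CC[C@]1(C)OC[C@H]3O[C@@]3(C)CC[C@@H]21 | target

**Count**
Total steps: 12. Longest linear sequence: 12 steps (from 1).

**Steps most likely to fail**

Step 9 (key step). The C10 radical may be reduced before it cyclises (net hydrogenation of the methylene), or may add with poor facial control, because attack at the δ-carbon of a twisted, weakly conjugated eight-membered dienone next to the quaternary C8 is slow. The fallback uses the established 1,4-mode and sets out from 11. Ketalisation of the C14 ketone (1,2-bis(trimethylsilyloxy)ethane, TMSOTf cat., CH2Cl2, −78 °C) gives the C14 ethylene ketal of 11, F2. Dess–Martin oxidation of the allylic C12 alcohol gives the ring enone ketal F3, an ordinary 1,4-acceptor with C9 as its β-carbon. Fe(acac)3/PhSiH3 should then close ring B by the known intramolecular Giese reaction to the tricyclic C12 ketone ketal F4, and NaBH4 gives the C12 alcohol F5. TsOH in wet acetone removes the ketal to the β-hydroxy ketone F6, which loses water in the same flask, and the route is rejoined at 15.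

Step 2. The chiral bromine carrier may discriminate poorly between the faces of the terminal olefin (C8 is too remote to help), and bromonium transfer between olefins may erode what selectivity there is. Loss of a C1 proton instead of a C20 proton is harmless, since the endocyclic isomer gives the same C10 radical in step 9. The fallback uses a known reagent and sets out from 2: Et2SBr·SbCl5Br (BDSB) in MeNO2 at −25 °C cyclises geranyl-type esters without a catalyst and should give 3 together with its ring-A diastereomer, (3S)-5-[(1R,3S)-3-bromo-2,2-dimethyl-6-methylidenecyclohexyl]-3-methylpent-1-en-3-yl acetate F1. The two are separated by preparative HPLC (if needed after methanolysis, at the stage of 4), and the route continues from 3.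

Step 7. The ruthenium carbene may come to rest on the vinyl carbon C9 and close a six-membered ring onto the ring-A methylene (a C9=C10 bond, with loss of C20), or may dimerise, instead of closing the oxocane. The fallback is a relay metathesis and sets out from 8: the LDA aldol addition is run with (2E)-octa-2,7-dienal in place of acrolein and gives the relay aldol adduct F7. The catalyst loads at the terminal olefin of the relay arm, expels cyclopentene and is thereby placed on C11, from where it can only close onto the C9 vinyl group; this gives 11, where the route is rejoined.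

**Further compounds**
F1 | step 2 | (3S)-5-[(1R,3S)-3-bromo-2,2-dimethyl-6-methylidenecyclohexyl]-3-methylpent-1-en-3-yl acetate | CC1(C)[C@@H](Br)CCC(=C)[C@H]1CC[C@](C)(OC(C)=O)C=C
F2 | step 9 | C14 ethylene ketal of 11 | CC1(C)[C@H](Br)CCC(=C)[C@@H]1CC[C@]1(C)OCC2(OCCO2)C(C)C(O)/C=C\1
F3 | step 9 | C12 ketone of F2 (oxocene enone ketal) | CC1(C)[C@H](Br)CCC(=C)[C@@H]1CC[C@]1(C)OCC2(OCCO2)C(C)C(=O)/C=C\1
F4 | step 9 | (3R,5S,8S,9S,10R)-3-bromo-8,15-epoxy-14,14-ethylenedioxylabdan-12-one (C13 epimers) | CC1(C)[C@H](Br)CC[C@]2(C)[C@@H]1CC[C@]1(C)OCC3(OCCO3)C(C)C(=O)C[C@@H]21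
F5 | step 9 | (3R,5S,8S,9S,10R)-3-bromo-8,15-epoxy-14,14-ethylenedioxylabdan-12-ol | CC1(C)[C@H](Br)CC[C@]2(C)[C@@H]1CC[C@]1(C)OCC3(OCCO3)C(C)C(O)C[C@@H]21
F6 | step 9 | (3R,5S,8S,9S,10R)-3-bromo-8,15-epoxy-12-hydroxylabdan-14-one | CC1(C)[C@H](Br)CC[C@]2(C)[C@@H]1CC[C@]1(C)OCC(=O)C(C)C(O)C[C@@H]21
F7 | step 7 | (5E)-1-{[(3S)-5-[(1S,3R)-3-bromo-2,2-dimethyl-6-methylidenecyclohexyl]-3-methylpent-1-en-3-yl]oxy}-4-hydroxy-3-methylundeca-5,10-dien-2-one | CC1(C)[C@H](Br)CCC(=C)[C@@H]1CC[C@](C)(OCC(=O)C(C)C(O)/C=C/CCCC=C)C=C
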